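**Strategy.** The plan rests on cutting the benzene ring at C1–C2 and C2–C3 (C1 carries the C7 oxymethyl group, C2 and C3 the bromines, C4 the aryl sulfate, C5 the phenol, C6 hydrogen). What remains, C7–C1–C6–C5(O)–C4(O)–C3, is the intact carbon chain of kojic acid with both catechol oxygens in place, so the precursor is a kojic acid diether (O4 benzyl, O7 triisopropylsilyl). In one operation nitromethane exchanges its carbon for the pyranone ring oxygen: addition, ring opening and aldol reclosure build the arene, put a nitrogen handle on C2 for installing both bromines, and deliver the old carbonyl as the free O5 phenol, already distinguished from O4.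

Key step: step 3

**Assumption.** The sulfate monoesters 14–17 are written as neutral hydrogen sulfates but would be handled as salts (14 and 15 as pyridinium or tetrabutylammonium salts, 17 as the dipotassium salt, which gives the drawn acid form on cation exchange).

**Design remarks.** TIPS = tri(propan-2-yl)silyl; Piv = 2,2-dimethylpropanoyl.
- O7 is carried as a TIPS ether and not as a second benzyl ether. A benzyl ether there would place a benzylic, oxygen-activated C–H in a 1,5-relationship to the C2 aryl radical of step 7, and BCl3 could cleave a dibenzylic ether on either side.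
- O4 is sulfated before O7 is unmasked. A para-hydroxybenzyl unit with a leaving group on C7 would eliminate to a quinone methide.
- Compound 3 is also offered commercially; buying it would shorten the route by one step.

**Route**

Step 1
Reactants: 1 kojic acid; 2 benzyl bromide
Product: 3 5-(benzyloxy)-2-(hydroxymethyl)-4H-pyran-4-one
Conditions: BnBr, NaOH, MeOH/H2O, 65 °C
Reagents that add atoms: none
Why: Williamson etherification: aqueous methanolic NaOH deprotonates only the acidic enolic 5-OH of kojic acid, so benzylation should occur there and leave the primary alcohol free.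

Step 2
Reactants: 3 5-(benzyloxy)-2-(hydroxymethyl)-4H-pyran-4-one
Product: 4 5-(benzyloxy)-2-({[tri(propan-2-yl)silyl]oxy}methyl)-4H-pyran-4-one
Conditions: TIPSCl, imidazole, DMF, 25 °C
Reagents that add atoms: chlorotri(propan-2-yl)silane, CC(C)[Si](Cl)(C(C)C)C(C)C
Why: Imidazole-promoted silylation of the primary alcohol gives a base-stable silyl ether that has no hydrogen on the atom attached to O7 for the later C2 aryl radical to abstract and that is eventually cleaved at Si–O, not at the benzylic C7–O bond.

Step 3
Reactants: 4 5-(benzyloxy)-2-({[tri(propan-2-yl)silyl]oxy}methyl)-4H-pyran-4-one; 5 nitromethane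
Product: 7 2-(benzyloxy)-4-nitro-5-({[tri(propan-2-yl)silyl]oxy}methyl)phenol, via ring-opened nitro diketone 6 (not isolated)
Conditions: MeNO2 (4 equiv), KOtBu (2.5 equiv), tBuOH/THF, 25 → 60 °C; then AcOH
Reagents that add atoms: none
Why: Potassium nitronate adds in Michael fashion to an oxygen-bearing ring carbon of the vinylogous ester (preferably the unsubstituted CH, the future C3), the resulting 2H-pyranyl enolate opens by E1cB cleavage of the C–O1 bond to the diketone enolate of 6, and the nitromethyl carbon, deprotonated again, attacks the freed ketone carbonyl (intramolecular Henry/aldol reaction) before water is lost and the dienone tautomerises to the nitrophenolate, so that C1–C2 and C2–C3 are both formed. The closest known reaction type is the ring transformation of 4-pyranones and pyrylium salts into 4-nitrophenols and nitroarenes with nitromethane and base (an addition/ring-opening/ring-closure sequence, also familiar from the pyranone-to-pyridinone exchange of kojic acid ethers with amines), applied here to a kojic acid diether. The benzene ring closes in a 6-(enolexo)-exo-trig aldol mode, and aromatisation makes the closure irreversible. No stereocentre is created. The only selectivity required is addition to the ring in preference to base-induced side reactions: attack at either oxygen-bearing carbon gives the same arene because the incoming carbon simply takes the place of O1, both hydroxyls are masked as base-stable ethers, and nitromethane is kept in excess over KOtBu so that the nitronate is the strongest base present. The former carbonyl oxygen emerges as the free O5 phenol while O4 keeps its benzyl group, which differentiates the two catechol oxygens.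

Step 4
Reactants: 7 2-(benzyloxy)-4-nitro-5-({[tri(propan-2-yl)silyl]oxy}methyl)phenol
Product: 8 2-(benzyloxy)-4-nitro-5-({[tri(propan-2-yl)silyl]oxy}methyl)phenyl 2,2-dimethylpropanoate
Conditions: PivCl, Et3N, DMAP (cat.), CH2Cl2, 0 → 25 °C
Reagents that add atoms: pivaloyl chloride, CC(C)(C)C(=O)Cl
Why: Nucleophile-catalysed (DMAP) acylation of the acidic nitrophenol masks O5 as a hindered ester, which blocks bromination ortho to a free phenol and oxidation of the coming para-aminophenol and can be removed at the very end by hydroxide.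

Step 5
Reactants: 8 2-(benzyloxy)-4-nitro-5-({[tri(propan-2-yl)silyl]oxy}methyl)phenyl 2,2-dimethylpropanoate
Product: 9 4-amino-2-(benzyloxy)-5-({[tri(propan-2-yl)silyl]oxy}methyl)phenyl 2,2-dimethylpropanoate
Conditions: Fe powder, NH4Cl, EtOH/H2O, 70 °C
Reagents that add atoms: none
Why: Béchamp-type reduction with Fe in aqueous NH4Cl should reduce only the nitro group, leaving the benzyl ether, the silyl ether and the aryl pivalate intact.

Step 6
Reactants: 9 4-amino-2-(benzyloxy)-5-({[tri(propan-2-yl)silyl]oxy}methyl)phenyl 2,2-dimethylpropanoate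
Product: 10 4-amino-2-(benzyloxy)-3-bromo-5-({[tri(propan-2-yl)silyl]oxy}methyl)phenyl 2,2-dimethylpropanoate
Conditions: NBS (1.0 equiv), MeCN, −20 → 0 °C
Reagents that add atoms: N-bromosuccinimide, O=C1CCC(=O)N1Br
Why: Electrophilic aromatic bromination directed by the amino group to its only free ortho position C3 (also ortho to the benzyloxy group), the para position being occupied by the pivaloyloxy carbon and C6 being meta to both donors.

Step 7
Reactants: 10 4-amino-2-(benzyloxy)-3-bromo-5-({[tri(propan-2-yl)silyl]oxy}methyl)phenyl 2,2-dimethylpropanoate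
Product: 12 2-(benzyloxy)-3,4-dibromo-5-({[tri(propan-2-yl)silyl]oxy}methyl)phenyl 2,2-dimethylpropanoate, via arenediazonium bromide 11 (not isolated)
Conditions: tBuONO, CuBr2, MeCN, 0 → 50 °C
Reagents that add atoms: CuBr2 (copper dibromide), Br[Cu]Br; tert-butyl nitrite, CC(C)(C)ON=O (its nitrogen appears only in intermediate 11)
Why: Sandmeyer bromination under non-aqueous conditions: the alkyl nitrite diazotises the amine, monovalent copper formed in the mixture reduces the diazonium ion to the C2 aryl radical, and CuBr2 transfers bromine to it faster than any hydrogen shift, since the silyl ether offers no activated 1,5-hydrogen.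

Step 8
Reactants: 12 2-(benzyloxy)-3,4-dibromo-5-({[tri(propan-2-yl)silyl]oxy}methyl)phenyl 2,2-dimethylpropanoate
Product: 13 3,4-dibromo-2-hydroxy-5-({[tri(propan-2-yl)silyl]oxy}methyl)phenyl 2,2-dimethylpropanoate
Conditions: BCl3, C6HMe5, CH2Cl2, −78 °C; then H2O
Reagents that add atoms: none
Why: Lewis-acid cleavage of the aryl benzyl ether with BCl3, with pentamethylbenzene as a non-basic scavenger of the benzyl cation (Friedel–Crafts capture), is selective at −78 °C over the aryl bromides, the aryl pivalate and the bulky primary silyl ether.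

Step 9
Reactants: 13 3,4-dibromo-2-hydroxy-5-({[tri(propan-2-yl)silyl]oxy}methyl)phenyl 2,2-dimethylpropanoate
Product: 14 3,4-dibromo-2-(sulfooxy)-5-({[tri(propan-2-yl)silyl]oxy}methyl)phenyl 2,2-dimethylpropanoate
Conditions: SO3·pyridine (5 equiv), pyridine, 45 °C
Reagents that add atoms: sulfur trioxide–pyridine complex, O=S(=O)([O-])[n+]1ccccc1
Why: O-sulfation of the phenol by SO3 transfer from its pyridine complex is carried out while C7 still bears the non-leaving silyloxy group, so the para-hydroxybenzyl unit can never expel a leaving group to a quinone methide, and the pivaloyl group should stay on O5 because O4 is the more acidic, bromine-flanked oxygen.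

Step 10
Reactants: 14 3,4-dibromo-2-(sulfooxy)-5-({[tri(propan-2-yl)silyl]oxy}methyl)phenyl 2,2-dimethylpropanoate
Product: 15 3,4-dibromo-5-(hydroxymethyl)-2-(sulfooxy)phenyl 2,2-dimethylpropanoate
Conditions: TBAF, AcOH (1:1), THF, 25 °C
Reagents that add atoms: none
Why: Fluoride-induced desilylation buffered with AcOH cleaves the Si–O bond only and should leave the aryl pivalate and the aryl sulfate anion untouched; with O4 sulfated the liberated benzylic alcohol is no longer prone to ionisation.

Step 11
Reactants: 15 3,4-dibromo-5-(hydroxymethyl)-2-(sulfooxy)phenyl 2,2-dimethylpropanoate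
Product: 17 [2,3-dibromo-5-hydroxy-4-(sulfooxy)phenyl]methyl hydrogen sulfate (target), via bis-sulfate pivalate 16 (not isolated)
Conditions: SO3·pyridine, DMF, 25 °C; then 1 M aq KOH, 0 → 25 °C; C18 desalting
Reagents that add atoms: sulfur trioxide–pyridine complex, O=S(=O)([O-])[n+]1ccccc1
Why: Sulfation of the primary benzylic alcohol with SO3·pyridine is followed in the same flask by saponification of the aryl pivalate, which hydroxide cleaves far faster than it attacks sulfate monoester anions, and the O5 phenoxide, being meta to C1, cannot expel the benzylic sulfate.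

**Compound list**

1 | kojic acid, 5-hydroxy-2-(hydroxymethyl)-4H-pyran-4-one | O=C1C=C(CO)OC=C1O | starting material
2 | benzyl bromide | BrCc1ccccc1 | starting material
3 | 5-(benzyloxy)-2-(hydroxymethyl)-4H-pyran-4-one | O=C1C=C(CO)OC=C1OCc1ccccc1 | intermediate
4 | 5-(benzyloxy)-2-({[tri(propan-2-yl)silyl]oxy}methyl)-4H-pyran-4-one | O=C1C=C(CO[Si](C(C)C)(C(C)C)C(C)C)OC=C1OCc1ccccc1 | intermediate
5 | nitromethane | C[N+](=O)[O-] | starting material
6 | (2E)-3-(benzyloxy)-1-nitro-7-{[tri(propan-2-yl)silyl]oxy}hept-2-ene-4,6-dione (ring-opened nitro diketone, not isolated) | [O-][N+](=O)C/C=C(OCc1ccccc1)\C(=O)CC(=O)CO[Si](C(C)C)(C(C)C)C(C)C | intermediate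
7 | 2-(benzyloxy)-4-nitro-5-({[tri(propan-2-yl)silyl]oxy}methyl)phenol | Oc1cc(CO[Si](C(C)C)(C(C)C)C(C)C)c([N+](=O)[O-])cc1OCc1ccccc1 | intermediate
8 | 2-(benzyloxy)-4-nitro-5-({[tri(propan-2-yl)silyl]oxy}methyl)phenyl 2,2-dimethylpropanoate | CC(C)(C)C(=O)Oc1cc(CO[Si](C(C)C)(C(C)C)C(C)C)c([N+](=O)[O-])cc1OCc1ccccc1 | intermediate
9 | 4-amino-2-(benzyloxy)-5-({[tri(propan-2-yl)silyl]oxy}methyl)phenyl 2,2-dimethylpropanoate | CC(C)(C)C(=O)Oc1cc(CO[Si](C(C)C)(C(C)C)C(C)C)c(N)cc1OCc1ccccc1 | intermediate
10 | 4-amino-2-(benzyloxy)-3-bromo-5-({[tri(propan-2-yl)silyl]oxy}methyl)phenyl 2,2-dimethylpropanoate | CC(C)(C)C(=O)Oc1cc(CO[Si](C(C)C)(C(C)C)C(C)C)c(N)c(Br)c1OCc1ccccc1 | intermediate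
11 | 3-(benzyloxy)-2-bromo-4-[(2,2-dimethylpropanoyl)oxy]-6-({[tri(propan-2-yl)silyl]oxy}methyl)benzenediazonium bromide (not isolated) | CC(C)(C)C(=O)Oc1cc(CO[Si](C(C)C)(C(C)C)C(C)C)c([N+]#N)c(Br)c1OCc1ccccc1.[Br-] | intermediate
12 | 2-(benzyloxy)-3,4-dibromo-5-({[tri(propan-2-yl)silyl]oxy}methyl)phenyl 2,2-dimethylpropanoate | CC(C)(C)C(=O)Oc1cc(CO[Si](C(C)C)(C(C)C)C(C)C)c(Br)c(Br)c1OCc1ccccc1 | intermediate
13 | 3,4-dibromo-2-hydroxy-5-({[tri(propan-2-yl)silyl]oxy}methyl)phenyl 2,2-dimethylpropanoate | CC(C)(C)C(=O)Oc1cc(CO[Si](C(C)C)(C(C)C)C(C)C)c(Br)c(Br)c1O | intermediate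
14 | 3,4-dibromo-2-(sulfooxy)-5-({[tri(propan-2-yl)silyl]oxy}methyl)phenyl 2,2-dimethylpropanoate | CC(C)(C)C(=O)Oc1cc(CO[Si](C(C)C)(C(C)C)C(C)C)c(Br)c(Br)c1OS(=O)(=O)O | intermediate
15 | 3,4-dibromo-5-(hydroxymethyl)-2-(sulfooxy)phenyl 2,2-dimethylpropanoate | CC(C)(C)C(=O)Oc1cc(CO)c(Br)c(Br)c1OS(=O)(=O)O | intermediate
16 | 3,4-dibromo-2-(sulfooxy)-5-[(sulfooxy)methyl]phenyl 2,2-dimethylpropanoate (bis-sulfate pivalate, not isolated) | CC(C)(C)C(=O)Oc1cc(COS(=O)(=O)O)c(Br)c(Br)c1OS(=O)(=O)O | intermediate
17 | [2,3-dibromo-5-hydroxy-4-(sulfooxy)phenyl]methyl hydrogen sulfate | O=S(=O)(O)OCc1cc(O)c(OS(=O)(=O)O)c(Br)c1Br | target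

**Totals and risks**

Total step count: 11. Longest linear sequence: 11 steps from kojic acid (10 if 3 is bought).

Steps most likely to fail:

1. Step 3. The nitronate may add too slowly to the electron-rich alkoxy-substituted pyranone (one oxygen-bearing carbon is deactivated by the neighbouring benzyloxy group, the other is hindered). Self-condensation of nitromethane or incomplete closure and dehydration of the opened chain could then dominate. The fallback sets out from 4 and keeps the same ring-forming bonds. O-Silylation of the carbonyl oxygen with TBSOTf (CH2Cl2, 0 °C) gives 5-(benzyloxy)-4-{[tert-butyl(dimethyl)silyl]oxy}-2-({[tri(propan-2-yl)silyl]oxy}methyl)pyrylium trifluoromethanesulfonate F1, a much stronger electrophile. MeNO2 and Et3N convert it by the pyrylium-to-nitrobenzene ring transformation (nitronate addition, electrocyclic opening of the 2H-pyran, nitro-aldol closure, loss of water) into {2-(benzyloxy)-4-nitro-5-({[tri(propan-2-yl)silyl]oxy}methyl)phenoxy}(tert-butyl)dimethylsilane F2. K2CO3 in MeOH then cleaves only the labile nitrophenyl silyl ether, and the route is rejoined at 7.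

2. Step 9. Sulfate transfer to the hindered, acidic O4 phenol may stay incomplete. The pivaloyl group may also drift from O5 to O4 in the basic medium, so that sulfate ends on the wrong oxygen in a salt mixture that is hard to separate. The fallback sets out from 13 and introduces the sulfate in protected, neutral form. Sulfonylation with 2,2,2-trichloroethyl chlorosulfate (Et3N, DMAP, THF, 0 °C) gives 3,4-dibromo-2-{[(2,2,2-trichloroethoxy)sulfonyl]oxy}-5-({[tri(propan-2-yl)silyl]oxy}methyl)phenyl 2,2-dimethylpropanoate F5. This diester can be purified on silica and its regiochemistry secured. Zn and HCO2NH4 in MeOH then remove the trichloroethyl group by reductive fragmentation, and the route is rejoined at 14.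

3. Step 7. Diazotisation of an amine flanked by bromine and the silyloxymethyl group may be sluggish, and the aryl radical may take up hydrogen instead of bromine. The fallback sets out from 9, whose amine has only one ortho substituent, and inverts the order in which the two bromines are introduced. The same nitrite/CuBr2 Sandmeyer reaction gives 2-(benzyloxy)-4-bromo-5-({[tri(propan-2-yl)silyl]oxy}methyl)phenyl 2,2-dimethylpropanoate F3. BCl3 with pentamethylbenzene (CH2Cl2, −78 °C) then frees the O4 phenol to give 4-bromo-2-hydroxy-5-({[tri(propan-2-yl)silyl]oxy}methyl)phenyl 2,2-dimethylpropanoate F4. NBS brominates the only free position ortho to that hydroxyl (C3), and the route is rejoined at 13.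

**Further compounds**

F1 | step 3 | 5-(benzyloxy)-4-{[tert-butyl(dimethyl)silyl]oxy}-2-({[tri(propan-2-yl)silyl]oxy}methyl)pyrylium trifluoromethanesulfonate | CC(C)[Si](OCc1cc(O[Si](C)(C)C(C)(C)C)c(OCc2ccccc2)c[o+]1)(C(C)C)C(C)C.[O-]S(=O)(=O)C(F)(F)F
F2 | step 3 | {2-(benzyloxy)-4-nitro-5-({[tri(propan-2-yl)silyl]oxy}methyl)phenoxy}(tert-butyl)dimethylsilane | CC(C)(C)[Si](C)(C)Oc1cc(CO[Si](C(C)C)(C(C)C)C(C)C)c([N+](=O)[O-])cc1OCc1ccccc1
F3 | step 7 | 2-(benzyloxy)-4-bromo-5-({[tri(propan-2-yl)silyl]oxy}methyl)phenyl 2,2-dimethylpropanoate | CC(C)(C)C(=O)Oc1cc(CO[Si](C(C)C)(C(C)C)C(C)C)c(Br)cc1OCc1ccccc1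
F4 | step 7 | 4-bromo-2-hydroxy-5-({[tri(propan-2-yl)silyl]oxy}methyl)phenyl 2,2-dimethylpropanoate | CC(C)(C)C(=O)Oc1cc(CO[Si](C(C)C)(C(C)C)C(C)C)c(Br)cc1O
F5 | step 9 | 3,4-dibromo-2-{[(2,2,2-trichloroethoxy)sulfonyl]oxy}-5-({[tri(propan-2-yl)silyl]oxy}methyl)phenyl 2,2-dimethylpropanoate | CC(C)(C)C(=O)Oc1cc(CO[Si](C(C)C)(C(C)C)C(C)C)c(Br)c(Br)c1OS(=O)(=O)OCC(Cl)(Cl)Cl
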